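**Strategy.** Ring B (C5–C10) is made one atom short. An amino acid-catalysed Robinson annulation gives a trans-hydrindanone in which ring A is fused to the five-membered ring C5–C6–C7–C8–C10. The key step inserts C9 between the C8 carbonyl carbon and quaternary C10: a β-oxido carbenoid 1,2-shift of C10 enlarges the ring and delivers the Δ8,9 lithium enolate regiospecifically, which is alkylated in the same flask by tert-butyl acrylate anti to the axial C10 methyl. This exploits the C8–C9–C10 array of ring B and sets the axial C9 chain. The ester then delivers the C8 oxygen as a cis-fused δ-lactone and ends as C13 of the diene.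

Key step: step 11

Remark: labdane numbering of the target is used for every intermediate (ring A = C1–C5 and C10; ring B = C5–C10; side chain C11–C16; C17 = methyl on C8; C18 = oxygenated carbon on C4; C19 = methyl on C4; C20 = methyl on C10). "Syn" and "anti" refer to the C10 methyl.

Step 1
Reactants: 1 2-methylcyclopentane-1,3-dione; 2 pent-1-en-3-one
Product: 3 2-methyl-2-(3-oxopentyl)cyclopentane-1,3-dione
Conditions: H2O, AcOH (cat.), 75 °C
Reagents that add atoms: none
Why: Michael addition of the enolised 1,3-dione to the vinyl ketone; no stereocentre is formed.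

Step 2
Reactants: 3 triketone
Product: 4 (7aR)-4,7a-dimethyl-2,3,7,7a-tetrahydro-1H-indene-1,5(6H)-dione
Conditions: (R)-phenylalanine (1 equiv), camphor-10-sulfonic acid (0.5 equiv), DMF, 25 → 70 °C; recrystallisation
Reagents that add atoms: none
Why: Hajos–Parrish reaction, in which the enamine of the (R)-amino acid selects one of the two enantiotopic ring carbonyls in the intramolecular aldol condensation, so that quaternary C10 should be set as R (the mirror image of the product from the natural (S)-amino acids).

Step 3
Reactants: 4 enedione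
Product: 5 (1R,7aR)-1-hydroxy-4,7a-dimethyl-1,2,3,6,7,7a-hexahydro-5H-inden-5-one (C8 hydroxyl syn)
Conditions: NaBH4, EtOH, −20 °C; AcOH
Reagents that add atoms: none
Why: Chemoselective hydride reduction of the saturated cyclopentanone beside the less electrophilic enone, with hydride adding anti to the C10 methyl; the C8 configuration is of no consequence because C8 is reoxidised in step 9.

Step 4
Reactants: 5 hydroxy enone
Product: 6 C4-benzyloxymethyl-C4-methyl Δ5(6)-3-ketone carrying C8–O–CH2OBn (C4 benzyloxymethyl anti and C4 methyl syn)
Conditions: KOt-Bu (2.4 equiv), THF, 0 °C; BnOCH2Cl (3 equiv), 0 °C → rt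
Reagents that add atoms: benzyl chloromethyl ether, ClCOCc1ccccc1 (two equivalents)
Why: Deconjugative α-alkylation of the extended potassium dienolate places the benzyloxymethyl group on C4 anti to the pseudo-axial C10 methyl and moves the alkene to C5=C6, while the C8 alkoxide is O-alkylated by the same reagent to a protecting formaldehyde acetal.

Step 5
Reactants: 6 ketone
Product: 8 3-deoxo Δ5(6)-alkene, via C3 hydrazone 7 (not isolated)
Conditions: N2H4·H2O, KOH, diethylene glycol, 130 °C then 200 °C
Reagents that add atoms: none
Why: Wolff–Kishner reduction (Huang-Minlon conditions) removes the C3 carbonyl; the acetal, the benzyl ether and the alkene, which cannot move into conjugation past quaternary C4, tolerate hot base.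

Step 6
Reactants: 8 alkene
Product: 10 trans-hydrindane C6 alcohol (H5 and C6–OH anti), via C6 alkylborane 9 (not isolated)
Conditions: BH3·THF, THF, 0 °C → rt; then NaOH, H2O2, 0 °C → rt
Reagents that add atoms: hydrogen peroxide, OO
Why: Hydroboration–oxidation, in which borane adds syn to the alkene face opposite the C4 and C10 methyl groups with boron on the less substituted C6, sets H5 and the C6 oxygen anti to the C10 methyl (trans ring fusion, later equatorial C6–O).

Step 7
Reactants: 10 alcohol
Product: 11 C6 benzyl ether
Conditions: NaH, BnBr, n-Bu4NI (cat.), THF/DMF, 0 °C → rt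
Reagents that add atoms: benzyl bromide, BrCc1ccccc1
Why: Williamson etherification of the secondary alkoxide; no stereocentre is touched.

Step 8
Reactants: 11 acetal
Product: 12 C8 alcohol
Conditions: HCl (cat.), MeOH, 50 °C
Reagents that add atoms: none
Why: Acid-catalysed transacetalisation cleaves the formaldehyde acetal on O8 selectively, since the two benzyl ethers are stable to dilute acid.

Step 9
Reactants: 12 alcohol
Product: 13 trans-hydrindan-8-one (6,18-bis-benzyl ether)
Conditions: n-Pr4NRuO4 (cat.), N-methylmorpholine N-oxide, 4 Å molecular sieves, CH2Cl2, rt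
Reagents that add atoms: none
Why: Ley–Griffith oxidation of the secondary alcohol under neutral conditions, which avoids β-elimination of the C6 benzyloxy group from the new ketone.

Step 10
Reactants: 13 ketone
Product: 14 8-(dibromomethyl) carbinol
Conditions: CH2Br2, LiN(i-Pr)2 (added to the ketone/CH2Br2 mixture), THF, −78 °C; AcOH, −78 °C
Reagents that add atoms: dibromomethane, BrCBr
Why: 1,2-Addition of dibromomethyllithium to the C8 carbonyl, expected from the face anti to the C10 methyl; the new C8 centre is lost in step 11, so either epimer serves.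

Step 11
Reactants: 14 dibromomethyl carbinol; 15 tert-butyl acrylate
Product: 18 ring-B keto ester (8-ketone with axial C9–CH2CH2CO2t-Bu), via β-oxido carbenoid 16 (not isolated), via lithium enolate 17 (not isolated)
Conditions: n-BuLi (2.1 equiv), THF, −95 → −40 °C; then 15, −78 °C; AcOH, −78 °C
Reagents that add atoms: none
Why: Deprotonation of the hydroxyl and bromine–lithium exchange give β-oxido carbenoid 16, whose alkoxide pushes the C8–C10 ring bond onto the carbenoid carbon (the future C9) as bromide leaves, so the five-membered ring C5–C6–C7–C8–C10 becomes six-membered ring B by a 1,2-shift (ring enlargement by one atom; no new ring is closed). The closest known reaction type is the β-oxido carbenoid ring enlargement of cycloalkanones with dibromomethyllithium, a Tiffeneau–Demjanov-type homologation in which the more substituted α-carbon migrates; here that is quaternary C10, which migrates with retention. The shift delivers directly the Δ8,9 lithium enolate 17, the regioisomer that deprotonation of the ring-enlarged ketone would not give. Michael addition of 17 to tert-butyl acrylate should occur at C9 on the face anti to the pseudo-axial C10 methyl, which creates the C9 stereocentre with the chain axial under substrate control. The step needs migration of C10 rather than C7 and capture of the kinetic enolate before proton exchange; the first rests on the migratory preference for the more substituted carbon, the second on the low temperature and the acidic quench at −78 °C, and the C8=C9 enolate cannot expel the C6 benzyloxy group, which would need the C7 enolate.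

Step 12
Reactants: 18 keto ester
Product: 20 cis-fused δ-lactone (C8 methyl syn; lactone oxygen on C8 anti and cis to the C9 chain), via 8-hydroxy tert-butyl ester 19 (not isolated)
Conditions: MeLi, CeCl3, THF, −78 °C; AcOH; then CF3CO2H, CH2Cl2, 0 °C → rt
Reagents that add atoms: methyllithium, [Li]C
Why: Organocerium 1,2-addition gives tertiary alcohol 19 (either C8 epimer), then acid cleaves the tert-butyl ester and ionises C8; the carboxyl on the axial C9 chain can reach the planar C8 cation only from its own face, so this SN1 lactonisation is stereoconvergent and should set C8 with oxygen cis to the chain and methyl axial.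

Step 13
Reactants: 20 lactone
Product: 21 6,18-diol lactone
Conditions: H2 (1 atm), Pd/C, EtOAc/EtOH, rt
Reagents that add atoms: none
Why: Hydrogenolysis of both benzyl ethers; the lactone and all stereocentres are untouched.

Step 14
Reactants: 21 diol
Product: 22 C18 tert-butyldimethylsilyl ether
Conditions: TBSCl, imidazole, DMF, 0 °C
Reagents that add atoms: tert-butyldimethylsilyl chloride, CC(C)(C)[Si](C)(C)Cl
Why: Silylation of the primary C18 hydroxyl is much faster than that of the hindered secondary C6 hydroxyl.

Step 15
Reactants: 22 lactone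
Product: 23 8-hydroxy C13 vinyl ketone
Conditions: CH2=CHMgBr (2.5 equiv), THF, −78 → −40 °C; AcOH, −78 °C
Reagents that add atoms: vinylmagnesium bromide, C=C[Mg]Br
Why: Grignard addition to the lactone carbonyl gives a magnesium hemiketal that should survive at low temperature, so the vinyl ketone is released only on the cold acidic quench and is not attacked twice; one equivalent of reagent is spent on the C6 hydroxyl.

Step 16
Reactants: 23 vinyl ketone
Product: 24 diene diol (C18 silyl ether)
Conditions: Ph3PCH3Br, KN(SiMe3)2, THF, −78 °C → rt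
Reagents that add atoms: methyltriphenylphosphonium bromide, C[P+](c1ccccc1)(c1ccccc1)c1ccccc1.[Br-]
Why: Wittig methylenation of the vinyl ketone gives the 2-substituted buta-1,3-diene; excess ylide covers the two free hydroxyl groups.

Step 17
Reactants: 24 diol
Product: 25 C6 acetate
Conditions: Ac2O, pyridine, DMAP (cat.), CH2Cl2, 0 °C → rt
Reagents that add atoms: acetic anhydride, CC(=O)OC(C)=O
Why: DMAP-catalysed acylation esterifies the secondary C6 hydroxyl, while the tertiary C8 hydroxyl should not react under these conditions.

Step 18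
Reactants: 25 silyl ether
Product: 26 target
Conditions: HF·pyridine, pyridine/THF, 0 °C → rt
Reagents that add atoms: none
Why: Desilylation under mildly acidic buffered conditions frees the C18 hydroxyl, avoids base-promoted acetyl migration from O6 to the nearby O18 and leaves the diene intact.

**Compound list**

1 | 2-methylcyclopentane-1,3-dione | CC1C(=O)CCC1=O | starting material
2 | pent-1-en-3-one (ethyl vinyl ketone) | C=CC(=O)CC | starting material
3 | 2-methyl-2-(3-oxopentyl)cyclopentane-1,3-dione | CCC(=O)CCC1(C)C(=O)CCC1=O | intermediate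
4 | (7aR)-4,7a-dimethyl-2,3,7,7a-tetrahydro-1H-indene-1,5(6H)-dione (C3 enone, C8 ketone, C10 R) | C[C@@]12CCC(=O)C(C)=C1CCC2=O | intermediate
5 | (1R,7aR)-1-hydroxy-4,7a-dimethyl-1,2,3,6,7,7a-hexahydro-5H-inden-5-one (C8–OH syn) | C[C@@]12CCC(=O)C(C)=C1CC[C@H]2O | intermediate
6 | Δ5(6)-3-ketone with C4 methyl syn, C4 CH2OBn anti, C8–OCH2OBn | C[C@@]12CCC(=O)[C@](C)(COCc3ccccc3)C1=CC[C@H]2OCOCc4ccccc4 | intermediate
7 | C3 hydrazone of 6 | C[C@@]12CCC(=NN)[C@](C)(COCc3ccccc3)C1=CC[C@H]2OCOCc4ccccc4 | intermediate (not isolated)
8 | 3-deoxo Δ5(6)-alkene | C[C@@]12CCC[C@](C)(COCc3ccccc3)C1=CC[C@H]2OCOCc4ccccc4 | intermediate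
9 | C6 alkylborane (boron anti) | C[C@@]12CCC[C@](C)(COCc3ccccc3)[C@H]1[C@H](B)C[C@H]2OCOCc4ccccc4 | intermediate (not isolated)
10 | trans-hydrindane C6 alcohol (H5 and C6–OH anti) | C[C@@]12CCC[C@](C)(COCc3ccccc3)[C@H]1[C@H](O)C[C@H]2OCOCc4ccccc4 | intermediate
11 | C6 benzyl ether | C[C@@]12CCC[C@](C)(COCc3ccccc3)[C@H]1[C@H](OCc5ccccc5)C[C@H]2OCOCc4ccccc4 | intermediate
12 | C8 alcohol (6,18-bis-benzyl ether) | C[C@@]12CCC[C@](C)(COCc3ccccc3)[C@H]1[C@H](OCc5ccccc5)C[C@H]2O | intermediate
13 | trans-hydrindan-8-one | C[C@@]12CCC[C@](C)(COCc3ccccc3)[C@H]1[C@H](OCc5ccccc5)CC2=O | intermediate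
14 | 8-(dibromomethyl) carbinol (C8–OH syn expected) | C[C@@]12CCC[C@](C)(COCc3ccccc3)[C@H]1[C@H](OCc5ccccc5)C[C@]2(O)C(Br)Br | intermediate
15 | tert-butyl acrylate | C=CC(=O)OC(C)(C)C | starting material
16 | β-oxido carbenoid (lithium alkoxide, α-bromo-α-lithio carbon) | C[C@@]12CCC[C@](C)(COCc3ccccc3)[C@H]1[C@H](OCc5ccccc5)C[C@]2(O[Li])C([Li])Br | intermediate (not isolated)
17 | ring-enlarged Δ8,9 lithium enolate | [Li]OC1=C[C@]2(C)CCC[C@](C)(COCc3ccccc3)[C@H]2[C@H](OCc4ccccc4)C1 | intermediate (not isolated)
18 | ring-B 8-ketone with axial C9–CH2CH2CO2t-Bu (chain anti) | CC(C)(C)OC(=O)CC[C@@H]1[C@]2(C)CCC[C@](C)(COCc3ccccc3)[C@H]2[C@H](OCc4ccccc4)CC1=O | intermediate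
19 | 8-hydroxy-8-methyl tert-butyl ester (shown as the expected major C8 epimer, OH syn) | CC(C)(C)OC(=O)CC[C@@H]1[C@]2(C)CCC[C@](C)(COCc3ccccc3)[C@H]2[C@H](OCc4ccccc4)C[C@@]1(C)O | intermediate (not isolated)
20 | cis-fused δ-lactone O8–C13 (C8 methyl syn, 6,18-bis-benzyl ether) | O=C1CC[C@@H]2[C@]3(C)CCC[C@](C)(COCc4ccccc4)[C@H]3[C@H](OCc5ccccc5)C[C@]2(C)O1 | intermediate
21 | 6,18-diol lactone | O=C1CC[C@@H]2[C@]3(C)CCC[C@](C)(CO)[C@H]3[C@H](O)C[C@]2(C)O1 | intermediate
22 | 18-O-TBS 6-hydroxy lactone | O=C1CC[C@@H]2[C@]3(C)CCC[C@](C)(CO[Si](C)(C)C(C)(C)C)[C@H]3[C@H](O)C[C@]2(C)O1 | intermediate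
23 | 6,8-dihydroxy C13 vinyl ketone (18-O-TBS) | C=CC(=O)CC[C@@H]1[C@]2(C)CCC[C@](C)(CO[Si](C)(C)C(C)(C)C)[C@H]2[C@H](O)C[C@]1(C)O | intermediate
24 | 18-O-TBS labda-13(16),14-diene-6,8-diol | C=CC(=C)CC[C@@H]1[C@]2(C)CCC[C@](C)(CO[Si](C)(C)C(C)(C)C)[C@H]2[C@H](O)C[C@]1(C)O | intermediate
25 | 6-acetate of 24 | C=CC(=C)CC[C@@H]1[C@]2(C)CCC[C@](C)(CO[Si](C)(C)C(C)(C)C)[C@H]2[C@H](OC(C)=O)C[C@]1(C)O | intermediate
26 | CNP0312185.2: 6-acetoxy-labda-13(16),14-diene-8,18-diol, 10R, with H5, C6–OAc, C8–OH, the C9 chain and C18 on the face opposite the C17, C19 and C20 methyl groups | C=CC(=C)CC[C@@H]1[C@]2(C)CCC[C@](C)(CO)[C@H]2[C@H](OC(C)=O)C[C@]1(C)O | target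

**Totals.** 18 steps in all; longest linear sequence 18 steps (1 → 26).

**Steps most likely to fail**

- **Step 11 (key step).** In the strongly basic one-pot medium the regiodefined enolate 17 may exchange protons with the ester enolate of its own adduct, or the acrylate may oligomerise. The consequences would be loss of the axial C9 configuration, scrambling of the enolate toward C7 and elimination of the C6 benzyloxy group. The fallback starts from 14: the same carbenoid rearrangement is run, but the enolate is silylated with Me3SiCl to give the isolable Δ8,9 trimethylsilyl enol ether F1. A Mukaiyama–Michael addition of F1 to 15, catalysed by Me3SiNTf2 in CH2Cl2 at −78 °C and followed by aqueous acidic work-up, forms the same C9–C11 bond anti to the C10 methyl under non-basic conditions. It returns to the route at 18.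

- **Step 12.** The C8 cation may lose a proton instead of being captured by the carboxyl group, and a C8=C9 alkene formed in this way could erase the C9 configuration. Enolisation of the hindered ketone by the methyl nucleophile is a further risk. The fallback starts from 18: Takai–Lombardo methylenation (Zn, CH2Br2, TiCl4) converts the C8 ketone without base into the exocyclic methylene ester F2. Iodolactonisation of F2 (I2, NaHCO3, MeCN, 0 °C) delivers the carboxyl oxygen to C8 from the face of the C9 chain, with loss of the tert-butyl group, and gives the iodomethyl lactone F3. Radical deiodination (Bu3SnH, AIBN, benzene, 80 °C) turns the iodomethyl group into the C8 methyl. It returns to the route at 20.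

- **Step 15.** The tetrahedral intermediate may collapse before the quench, so that the liberated vinyl ketone suffers a second 1,2- or 1,4-addition of the Grignard reagent or polymerises. The fallback starts from 22: aminolysis with MeNH(OMe)·HCl and AlMe3 in CH2Cl2 opens the lactone to the 8-hydroxy N-methoxy-N-methyl amide F4. Addition of CH2=CHMgBr to F4 stops at the chelated stage and gives the vinyl ketone on work-up. It returns to the route at 23.

**Further compounds**

F1 | step 11 | Δ8,9 trimethylsilyl enol ether of the ring-enlarged ketone | C[Si](C)(C)OC1=C[C@]2(C)CCC[C@](C)(COCc3ccccc3)[C@H]2[C@H](OCc4ccccc4)C1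
F2 | step 12 | 8(17)-methylene tert-butyl ester | CC(C)(C)OC(=O)CC[C@@H]1[C@]2(C)CCC[C@](C)(COCc3ccccc3)[C@H]2[C@H](OCc4ccccc4)CC1=C
F3 | step 12 | 8-(iodomethyl) cis-fused δ-lactone | O=C1CC[C@@H]2[C@]3(C)CCC[C@](C)(COCc4ccccc4)[C@H]3[C@H](OCc5ccccc5)C[C@]2(CI)O1
F4 | step 15 | 8-hydroxy N-methoxy-N-methyl amide | CON(C)C(=O)CC[C@@H]1[C@]2(C)CCC[C@](C)(CO[Si](C)(C)C(C)(C)C)[C@H]2[C@H](O)C[C@]1(C)O
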